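A small charge of second end groups at a time is what south gives its first end groups: the 0.459 M arrives over 8.0 min, while protic impurity stands in the flask from the start. So I follow one first end group and ask its chances at the fork between becoming a link and leaving some other way.

| flask | first end groups | second end groups | protic impurity | temperature | remark | time |
|---|---|---|---|---|---|---|
| epsilon | 0.45 M | 0.459 M | 0.45 M | 60 °C | run made earlier |  |
| zeta | 0.68 M | 0.459 M | 0.45 M | 60 °C | run made earlier |  |
| south | 0.45 M | 0.459 M (fed, over 8.0 min) | 0.450 M | 60 °C | all else is in the flask from the start; the feed brings no volume worth counting | 10 min |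
| north-west | 0.45 M (fed, over 8.0 min) | 0.459 M | 0.450 M | 60 °C | all else is in the flask from the start; the feed brings no volume worth counting | 10 min |
| north | 0.45 M (fed, over 2.0 min) | 0.459 M | 0.450 M | 60 °C | all else is in the flask from the start; the feed brings no volume worth counting | 10 min |
| east | 0.45 M | 0.459 M (fed, over 8.0 min) | 0.450 M |  | the addition at 40 °C, then warmed to 60 °C; the feed brings no volume worth counting | 10 min |
| south-east | 0.45 M | 0.459 M | 0.450 M |  | everything together at the start at 40 °C, warmed to 60 °C at 8.0 min | 10 min |

| run | time / min | links / % | first end groups / % |
|---|---|---|---|
| epsilon | 1.33 | 33 | 60 |
| epsilon | 3.00 | 43 | 38 |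
| epsilon | 4.00 | 44 | 29 |
| epsilon | 6.00 | 51 | 18 |
| epsilon | 8.00 | 54 | 15 |
| epsilon | 10.0 | 58 | 12 |
| zeta | 0.417 | 15 | 83 |
| zeta | 0.833 | 18 | 72 |
| zeta | 1.33 | 29 | 62 |
| zeta | 1.50 | 28 | 58 |
| zeta | 2.00 | 33 | 49 |
| zeta | 2.50 | 35 | 45 |
| zeta | 3.00 | 38 | 41 |

(standard deviation of a reading: 2 percentage points)

- the numbers in the tables scatter with a standard deviation of 2 percentage points
- the earlier runs do not show what temperature does; that part of a forecast is a guess

1. which flask leads in amount of links, in percent of the first end groups charged ("all alike" within 1.5 percentage points) (south / north-west / north / east / south-east / all alike)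
2. how much links is there at the end, in percent of the first end groups charged: south
3. how much links is there at the end, in percent of the first end groups charged: north-west
4. how much links is there at the end, in percent of the first end groups charged: north
5. how much links is there at the end, in percent of the first end groups charged: east
6. how much links is there at the end, in percent of the first end groups charged: south-east

The link share, a selectivity, is links formed per first end group consumed. If the other exit needs no second end groups, the share is c(second end groups) divided by the sum of c(second end groups) and one constant concentration. I read that constant in two ways, taking c(second end groups) as charged. At 1.33 min the epsilon run shows a gap between consumed and linked of 7 percentage points, which gives 0.0974 M. The zeta run, with 0.68 M of first end groups, shows 9 points at 1.33 min, which gives 0.142 M. The two ways part, and I take the scatter for the cheat: the gaps differ by 2 points and the links by 4 points, against 2 points on each reading. Their mean, 0.120 M, is my even-odds concentration, the c(second end groups) at which a first end group is as likely to become a link as to leave another way.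

Now south. The epsilon run gives a rough link constant of 0.541 L mol⁻¹ min⁻¹. Second end groups are not read, so I guess that protic impurity, at its equal charge, takes them as fast as first end groups do. The feed then holds c(second end groups) near 0.118 M, close to the even-odds concentration. The fork gives a share of 0.496, and with the consumption of the epsilon run, 88.0 %, I commit to 43.6 % links in south.

The forecast puts north in front with 56 %, and gives 46 % for south, 48 % for north-west, 39 % for east and 47 % for south-east. Of south it says “the late arrival costs time”. My figure for south is lower than the forecast's.

    first end groups + links → side product (k = 0.0159 L mol⁻¹ min⁻¹, Ea = 77.0 kJ mol⁻¹)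
    first end groups ⇌ dormant form (K = 30.2, k = 0.0845 min⁻¹, Ea = 104 kJ mol⁻¹, ΔH = −62.0 kJ mol⁻¹)
    first end groups + second end groups → links (k = 0.872 L mol⁻¹ min⁻¹, Ea = 75.0 kJ mol⁻¹)
    second end groups + protic impurity → quenched reagent (k = 0.300 L mol⁻¹ min⁻¹, Ea = 81.0 kJ mol⁻¹)
    first end groups + second end groups → rings, rate k5*[first end groups] as long as [second end groups] is above zero (k = 0.00470 min⁻¹, Ea = 104 kJ mol⁻¹)
    (constants at 60 °C)

The flasks give 40.3 % links in south, 40.3 % in north-west, 52.1 % in north, 43.1 % in east and 48.8 % in south-east, so north leads. South holds 41.5 % dormant form at 10.0 min, which counts among the first end groups no longer free. Its mean c(second end groups) over the first 8.0 min is 0.108 M, so the even-odds concentration gives a share of 0.474, and its links over first end groups no longer free at 10.0 min come to 0.473. The neighbour of south charged with 1.8 M of second end groups ends with 1.07 M of them, which gives a share of 0.899, yet its links over first end groups no longer free are lower, at 0.739.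

The earlier runs and the new flask come from a simulation for an exercise, noise included.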